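**Plan**

- Retrosynthesis (diene carbons Ca to Cd counted from the oxolane): the Cb–Cc bond is cut first (alkenylboronate + alkenyl iodide), then Ca=Cb and Cc=Cd (two aldehydes), then O1–C5 and C5–H of the oxolane (open-chain hydroxy methyl ketone), then C5–CH3 (lactone + MeLi); in the other half O2–C1 and C3–C4 of the isocoumarin are cut (chlorinated orsellinate + acetyl unit).
- Forward: 2-deoxy-L-ribose → silylated lactone → hydroxy methyl ketone → oxolane ring (step 4) → aldehyde → (E)-alkenylboronate; methyl orsellinate → 5-chloro toluate → benzylic acylation → pyranone ring of the isocoumarin (step 11) → aldehyde → (E)-alkenyl iodide; Suzuki–Miyaura coupling joins the halves (step 15) and fluoride frees the three hydroxyls (step 16).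
- Enabling feature: the oxolane O1–C2–C3–C4–C5 is a 1-C-methyl-1,2-dideoxy-L-ribofuranose; C2 (carbon branch) and C3 (hydroxyl) match C4 and C3 of 2-deoxy-L-ribose, and C5, flanked by O1 and the methyl group, is a ketal-level carbon that can be made by reducing a cyclic oxocarbenium ion.
- Stereochemistry: C2 and C3 come unchanged from the sugar; C5 is set by hydride delivery to the oxocarbenium ion on the face cis to the C3 silyloxy group; both E double bonds come from chromium-mediated aldehyde olefinations and are retained in the coupling.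

Key step: step 4

Remark: the MeLi adduct of the silylated lactone is a ring–chain tautomeric pair; it is numbered and drawn as the open hydroxy ketone, and the closed hemiketal is counted as the first intermediate of the reduction step.

**Route**

Step 1
Reactants: 1 2-deoxy-L-ribose
Product: 2 2-deoxy-L-ribono-1,4-lactone [(4R,5S)-4-hydroxy-5-(hydroxymethyl)oxolan-2-one]
Conditions: Br2, H2O, rt, dark; excess Br2 and HBr removed by evaporation
Reagents that add atoms: none
Why: Bromine-water oxidation of the aldose hemiacetal gives the aldonic acid, which closes to the five-membered lactone on concentration, and the two stereocentres are not touched.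

Step 2
Reactants: 2 2-deoxy-L-ribono-1,4-lactone
Product: 3 (4R,5S)-4-(tert-butyldimethylsilyloxy)-5-[(tert-butyldimethylsilyloxy)methyl]oxolan-2-one
Conditions: TBSCl (2.5 equiv), imidazole, DMF, rt
Reagents that add atoms: tert-butyldimethylsilyl chloride, CC(C)(C)[Si](C)(C)Cl
Why: Imidazole-promoted O-silylation protects both hydroxyls, and the primary and secondary silyl ethers differ enough in steric demand to allow the later selective release of the primary one.

Step 3
Reactants: 3 (4R,5S)-4-(tert-butyldimethylsilyloxy)-5-[(tert-butyldimethylsilyloxy)methyl]oxolan-2-one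
Product: 5 (4R,5S)-4,6-bis(tert-butyldimethylsilyloxy)-5-hydroxyhexan-2-one, via lithium hemiketalate 4 (not isolated)
Conditions: MeLi (1.1 equiv), THF, −78 °C; sat. aq. NH4Cl, −78 °C → rt
Reagents that add atoms: methyllithium, [Li]C
Why: 1,2-Addition of an organolithium to a lactone stops at the tetrahedral lithium hemiketalate at −78 °C, so only one methyl group should be taken up and protonation releases the 1-deoxy-ketose, as in organolithium additions to protected aldonolactones.

Step 4
Reactants: 5 (4R,5S)-4,6-bis(tert-butyldimethylsilyloxy)-5-hydroxyhexan-2-one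
Product: 8 (2S,3R,5R)-3-(tert-butyldimethylsilyloxy)-2-[(tert-butyldimethylsilyloxy)methyl]-5-methyloxolane, via cyclic hemiketal 6 (not isolated), via oxocarbenium ion 7 (not isolated)
Conditions: Et3SiH (3 equiv), BF3·OEt2 (2 equiv), CH2Cl2, −78 → −40 °C; sat. aq. NaHCO3
Reagents that add atoms: none
Why: BF3·OEt2 closes the open form 5 to hemiketal 6 by 5-exo-trig addition of its free hydroxyl (the later O1) to the ketone carbon (the later C5) and then ionizes 6 to the five-membered oxocarbenium ion 7, to which Et3SiH transfers hydride, so that the O1–C5 ring bond and the C5–H bond arise in one operation. The closest known reaction type is the silane/Lewis acid reduction (ionic hydrogenation) of furanose hemiketals made from aldonolactones and organolithiums, the usual entry to β-C-glycosides of 2-deoxyribose. The new stereocentre C5 is controlled by the C3 silyloxy group: in the preferred envelope of 7 this group is pseudoaxial and the hydride enters on the inside face of the envelope, cis to it. The methyl group should therefore end trans to the C3 oxygen and cis to the C2 branch, which is 5R with the 2,5-cis geometry of the target. The step needs facial selectivity and intact silyl ethers; the first rests on this one controlling substituent in a ring whose other two centres are already fixed by the sugar, the second on low temperature and the absence of any nucleophile other than the silane.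

Step 5
Reactants: 8 (2S,3R,5R)-3-(tert-butyldimethylsilyloxy)-2-[(tert-butyldimethylsilyloxy)methyl]-5-methyloxolane
Product: 9 [(2S,3R,5R)-3-(tert-butyldimethylsilyloxy)-5-methyloxolan-2-yl]methanol
Conditions: TFA/H2O/THF (1:1:4), 0 °C
Reagents that add atoms: none
Why: Acid-catalysed hydrolysis of silyl ethers is much faster at the unhindered primary position than at the secondary one, the selectivity used for 5'-desilylation of bis-silylated deoxynucleosides.

Step 6
Reactants: 9 [(2S,3R,5R)-3-(tert-butyldimethylsilyloxy)-5-methyloxolan-2-yl]methanol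
Product: 10 (2R,3R,5R)-3-(tert-butyldimethylsilyloxy)-5-methyloxolane-2-carbaldehyde
Conditions: Dess–Martin periodinane, CH2Cl2, 0 °C → rt; used at once without chromatography
Reagents that add atoms: none
Why: Dess–Martin oxidation gives the aldehyde under non-basic conditions, so the α-alkoxy centre C2 should not epimerize and the β-silyloxy group should not be eliminated (the descriptor at C2 changes only through the priority rules).

Step 7
Reactants: 10 (2R,3R,5R)-3-(tert-butyldimethylsilyloxy)-5-methyloxolane-2-carbaldehyde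
Product: 11 (2S,3R,5R)-3-(tert-butyldimethylsilyloxy)-5-methyl-2-[(E)-2-(4,4,5,5-tetramethyl-1,3,2-dioxaborolan-2-yl)ethenyl]oxolane
Conditions: CrCl2 (8 equiv), Cl2CHB(pin) (2 equiv), LiI (4 equiv), THF, rt
Reagents that add atoms: 2-(dichloromethyl)-4,4,5,5-tetramethyl-1,3,2-dioxaborolane, ClC(Cl)B1OC(C)(C)C(C)(C)O1
Why: Takai–Utimoto borylolefination, in which the geminal dichromium reagent adds to the aldehyde and eliminates to the (E)-alkenylboronate, is non-basic and therefore leaves C2 untouched while fixing the Ca=Cb geometry.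

Step 8
Reactants: 12 methyl 2,4-dihydroxy-6-methylbenzoate (methyl orsellinate)
Product: 13 methyl 3-chloro-4,6-dihydroxy-2-methylbenzoate
Conditions: SO2Cl2 (1.05 equiv), Et2O, 0 °C → rt
Reagents that add atoms: sulfuryl chloride, O=S(=O)(Cl)Cl
Why: Electrophilic aromatic chlorination of orsellinic acid derivatives favours the position para to the hydrogen-bonded hydroxyl and next to the methyl group, and one equivalent of SO2Cl2 should limit dichlorination.

Step 9
Reactants: 13 methyl 3-chloro-4,6-dihydroxy-2-methylbenzoate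
Product: 14 methyl 3-chloro-4,6-bis(methoxymethoxy)-2-methylbenzoate
Conditions: NaH (2.5 equiv), MOMCl (2.5 equiv), DMF, 0 °C → rt
Reagents that add atoms: chloromethyl methyl ether, COCCl
Why: Williamson-type O-alkylation of both phenoxides gives acetal ethers that tolerate the amide base of the next step and leave later under acid.

Step 10
Reactants: 14 methyl 3-chloro-4,6-bis(methoxymethoxy)-2-methylbenzoate
Product: 17 methyl 3-chloro-4,6-bis(methoxymethoxy)-2-(2-oxopropyl)benzoate, via benzylic lithium species 15 (not isolated), via lithium aminal alkoxide 16 (not isolated)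
Conditions: LiN(iPr)2 (2.1 equiv), THF, −78 °C; MeC(O)N(OMe)Me, −78 °C; sat. aq. NH4Cl
Reagents that add atoms: N-methoxy-N-methylacetamide, CC(=O)N(C)OC
Why: Lateral lithiation of the ortho-toluate followed by Weinreb ketone synthesis should give the methyl ketone only on work-up, because the chelated tetrahedral adduct is stable, and aryne formation is excluded because no ring hydrogen lies next to chlorine.

Step 11
Reactants: 17 methyl 3-chloro-4,6-bis(methoxymethoxy)-2-(2-oxopropyl)benzoate
Product: 19 5-chloro-6,8-dihydroxy-3-methyl-1H-isochromen-1-one, via dihydroxy keto ester 18 (not isolated)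
Conditions: HCl (3 M in MeOH), 50 °C; then TsOH·H2O (cat.), toluene, reflux with removal of MeOH
Reagents that add atoms: none
Why: Acidic methanolysis removes both MOM acetals, and the freed keto ester should then undergo acid-catalysed enol lactonization (6-exo-trig attack of the ketone oxygen on the hydrogen-bonded ortho ester, loss of methanol) to the isocoumarin.

Step 12
Reactants: 19 5-chloro-6,8-dihydroxy-3-methyl-1H-isochromen-1-one
Product: 20 5-chloro-3-methyl-6,8-bis(triisopropylsilyloxy)-1H-isochromen-1-one
Conditions: TIPSOTf (2.5 equiv), 2,6-lutidine, CH2Cl2, 0 °C → rt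
Reagents that add atoms: triisopropylsilyl trifluoromethanesulfonate, CC(C)[Si](OS(=O)(=O)C(F)(F)F)(C(C)C)C(C)C
Why: O-Silylation with a silyl triflate is strong enough for the chelated 8-hydroxyl, and aryl TIPS ethers should withstand the oxidation and the aqueous base of the coupling yet leave with fluoride.

Step 13
Reactants: 20 5-chloro-3-methyl-6,8-bis(triisopropylsilyloxy)-1H-isochromen-1-one
Product: 21 5-chloro-1-oxo-6,8-bis(triisopropylsilyloxy)-1H-isochromene-3-carbaldehyde
Conditions: SeO2 (1.5 equiv), 1,4-dioxane, 100 °C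
Reagents that add atoms: selenium dioxide, O=[Se]=O
Why: Riley oxidation (ene reaction, then [2,3]-sigmatropic shift) converts the allylic-type methyl group on C3 into the aldehyde, the known way from 3-methylisocoumarins to isocoumarin-3-carbaldehydes.

Step 14
Reactants: 21 5-chloro-1-oxo-6,8-bis(triisopropylsilyloxy)-1H-isochromene-3-carbaldehyde
Product: 22 5-chloro-3-[(E)-2-iodoethenyl]-6,8-bis(triisopropylsilyloxy)-1H-isochromen-1-one
Conditions: CrCl2 (6 equiv), CHI3 (2 equiv), THF, 0 °C → rt, dark
Reagents that add atoms: iodoform, IC(I)I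
Why: Takai iodoolefination of an aryl-type aldehyde should give the (E)-alkenyl iodide (Cc=Cd) through the iodo-substituted geminal dichromium species, without touching aryl chloride, lactone or silyl ethers.

Step 15
Reactants: 11 (2S,3R,5R)-3-(tert-butyldimethylsilyloxy)-5-methyl-2-[(E)-2-(4,4,5,5-tetramethyl-1,3,2-dioxaborolan-2-yl)ethenyl]oxolane; 22 5-chloro-3-[(E)-2-iodoethenyl]-6,8-bis(triisopropylsilyloxy)-1H-isochromen-1-one
Product: 23 3-[(1E,3E)-4-[(2S,3R,5R)-3-(tert-butyldimethylsilyloxy)-5-methyloxolan-2-yl]buta-1,3-dien-1-yl]-5-chloro-6,8-bis(triisopropylsilyloxy)-1H-isochromen-1-one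
Conditions: Pd(dppf)Cl2·CH2Cl2 (5 mol%), K3PO4 (2 M aq.), THF, rt, degassed
Reagents that add atoms: none
Why: Suzuki–Miyaura coupling of an (E)-alkenyl iodide with an (E)-alkenylboronate proceeds with retention at both partners to give the (E,E)-diene, and zerovalent palladium inserts into the alkenyl iodide far faster than into the aryl chloride.

Step 16
Reactants: 23 3-[(1E,3E)-4-[(2S,3R,5R)-3-(tert-butyldimethylsilyloxy)-5-methyloxolan-2-yl]buta-1,3-dien-1-yl]-5-chloro-6,8-bis(triisopropylsilyloxy)-1H-isochromen-1-one
Product: 24 5-chloro-6,8-dihydroxy-3-[(1E,3E)-4-[(2S,3R,5R)-3-hydroxy-5-methyloxolan-2-yl]buta-1,3-dien-1-yl]-1H-isochromen-1-one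
Conditions: Bu4NF/AcOH (1:1, 6 equiv), THF, 0 °C → rt
Reagents that add atoms: none
Why: Fluoride desilylation should cleave the two aryl TIPS ethers and the secondary TBS ether, the acetic acid buffer protects the lactone and the dienyl ether, and no stereocentre is affected.

**Compound list**

1 | 2-deoxy-L-ribose, (3R,4S)-3,4,5-trihydroxypentanal, drawn open-chain | O=CC[C@@H](O)[C@@H](O)CO | starting material
2 | 2-deoxy-L-ribono-1,4-lactone, (4R,5S)-4-hydroxy-5-(hydroxymethyl)oxolan-2-one | O=C1C[C@@H](O)[C@H](CO)O1 | intermediate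
3 | (4R,5S)-4-(tert-butyldimethylsilyloxy)-5-[(tert-butyldimethylsilyloxy)methyl]oxolan-2-one | O=C1C[C@@H](O[Si](C)(C)C(C)(C)C)[C@H](CO[Si](C)(C)C(C)(C)C)O1 | intermediate
4 | lithium (4R,5S)-4-(tert-butyldimethylsilyloxy)-5-[(tert-butyldimethylsilyloxy)methyl]-2-methyloxolan-2-olate, both C2 epimers | [Li+].CC1([O-])C[C@@H](O[Si](C)(C)C(C)(C)C)[C@H](CO[Si](C)(C)C(C)(C)C)O1 | intermediate (not isolated)
5 | (4R,5S)-4,6-bis(tert-butyldimethylsilyloxy)-5-hydroxyhexan-2-one, in ring–chain equilibrium with its hemiketal | CC(=O)C[C@@H](O[Si](C)(C)C(C)(C)C)[C@H](CO[Si](C)(C)C(C)(C)C)O | intermediate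
6 | (4R,5S)-4-(tert-butyldimethylsilyloxy)-5-[(tert-butyldimethylsilyloxy)methyl]-2-methyloxolan-2-ol, both C2 epimers | CC1(O)C[C@@H](O[Si](C)(C)C(C)(C)C)[C@H](CO[Si](C)(C)C(C)(C)C)O1 | intermediate (not isolated)
7 | (2S,3R)-3-(tert-butyldimethylsilyloxy)-2-[(tert-butyldimethylsilyloxy)methyl]-5-methyl-3,4-dihydro-2H-furan-1-ium hydroxytrifluoroborate | CC=1C[C@@H](O[Si](C)(C)C(C)(C)C)[C@H](CO[Si](C)(C)C(C)(C)C)[O+]=1.O[B-](F)(F)F | intermediate (not isolated)
8 | (2S,3R,5R)-3-(tert-butyldimethylsilyloxy)-2-[(tert-butyldimethylsilyloxy)methyl]-5-methyloxolane | C[C@@H]1C[C@@H](O[Si](C)(C)C(C)(C)C)[C@H](CO[Si](C)(C)C(C)(C)C)O1 | intermediate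
9 | [(2S,3R,5R)-3-(tert-butyldimethylsilyloxy)-5-methyloxolan-2-yl]methanol | C[C@@H]1C[C@@H](O[Si](C)(C)C(C)(C)C)[C@H](CO)O1 | intermediate
10 | (2R,3R,5R)-3-(tert-butyldimethylsilyloxy)-5-methyloxolane-2-carbaldehyde | C[C@@H]1C[C@@H](O[Si](C)(C)C(C)(C)C)[C@H](C=O)O1 | intermediate
11 | (2S,3R,5R)-3-(tert-butyldimethylsilyloxy)-5-methyl-2-[(E)-2-(4,4,5,5-tetramethyl-1,3,2-dioxaborolan-2-yl)ethenyl]oxolane | C[C@@H]1C[C@@H](O[Si](C)(C)C(C)(C)C)[C@H](/C=C/B2OC(C)(C)C(C)(C)O2)O1 | intermediate
12 | methyl 2,4-dihydroxy-6-methylbenzoate (methyl orsellinate) | COC(=O)c1c(C)cc(O)cc1O | starting material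
13 | methyl 3-chloro-4,6-dihydroxy-2-methylbenzoate | COC(=O)c1c(C)c(Cl)c(O)cc1O | intermediate
14 | methyl 3-chloro-4,6-bis(methoxymethoxy)-2-methylbenzoate | COC(=O)c1c(C)c(Cl)c(OCOC)cc1OCOC | intermediate
15 | [2-chloro-6-(methoxycarbonyl)-3,5-bis(methoxymethoxy)phenyl]methyllithium | COC(=O)c1c(C[Li])c(Cl)c(OCOC)cc1OCOC | intermediate (not isolated)
16 | lithium 1-[2-chloro-6-(methoxycarbonyl)-3,5-bis(methoxymethoxy)phenyl]-2-[methoxy(methyl)amino]propan-2-olate | [Li+].COC(=O)c1c(CC(C)([O-])N(C)OC)c(Cl)c(OCOC)cc1OCOC | intermediate (not isolated)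
17 | methyl 3-chloro-4,6-bis(methoxymethoxy)-2-(2-oxopropyl)benzoate | COC(=O)c1c(CC(C)=O)c(Cl)c(OCOC)cc1OCOC | intermediate
18 | methyl 3-chloro-4,6-dihydroxy-2-(2-oxopropyl)benzoate | COC(=O)c1c(CC(C)=O)c(Cl)c(O)cc1O | intermediate (not isolated)
19 | 5-chloro-6,8-dihydroxy-3-methyl-1H-isochromen-1-one | Cc1cc2c(Cl)c(O)cc(O)c2c(=O)o1 | intermediate
20 | 5-chloro-3-methyl-6,8-bis(triisopropylsilyloxy)-1H-isochromen-1-one | Cc1cc2c(Cl)c(O[Si](C(C)C)(C(C)C)C(C)C)cc(O[Si](C(C)C)(C(C)C)C(C)C)c2c(=O)o1 | intermediate
21 | 5-chloro-1-oxo-6,8-bis(triisopropylsilyloxy)-1H-isochromene-3-carbaldehyde | O=Cc1cc2c(Cl)c(O[Si](C(C)C)(C(C)C)C(C)C)cc(O[Si](C(C)C)(C(C)C)C(C)C)c2c(=O)o1 | intermediate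
22 | 5-chloro-3-[(E)-2-iodoethenyl]-6,8-bis(triisopropylsilyloxy)-1H-isochromen-1-one | I/C=C/c1cc2c(Cl)c(O[Si](C(C)C)(C(C)C)C(C)C)cc(O[Si](C(C)C)(C(C)C)C(C)C)c2c(=O)o1 | intermediate
23 | 3-[(1E,3E)-4-[(2S,3R,5R)-3-(tert-butyldimethylsilyloxy)-5-methyloxolan-2-yl]buta-1,3-dien-1-yl]-5-chloro-6,8-bis(triisopropylsilyloxy)-1H-isochromen-1-one | C[C@@H]1C[C@@H](O[Si](C)(C)C(C)(C)C)[C@H](/C=C/C=C/c2cc3c(Cl)c(O[Si](C(C)C)(C(C)C)C(C)C)cc(O[Si](C(C)C)(C(C)C)C(C)C)c3c(=O)o2)O1 | intermediate
24 | 5-chloro-6,8-dihydroxy-3-[(1E,3E)-4-[(2S,3R,5R)-3-hydroxy-5-methyloxolan-2-yl]buta-1,3-dien-1-yl]-1H-isochromen-1-one | C[C@@H]1C[C@@H](O)[C@H](/C=C/C=C/c2cc3c(Cl)c(O)cc(O)c3c(=O)o2)O1 | target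

**Step count and risks**

Total steps: 16 (steps 1–7 on the oxolane half, steps 8–14 on the isocoumarin half, steps 15 and 16 after the union).
Longest linear sequence: 9 steps (either half plus steps 15 and 16).

Steps most likely to fail:

Step 3. What may go wrong: MeLi acts as a base and removes a proton next to the lactone carbonyl, so that the silyloxy group on the neighbouring carbon is eliminated, or the hemiketalate opens early and takes up a second methyl group. Fallback: the route sets out again from 3 and the carbon is brought in as a titanium methylidene instead of a basic nucleophile. Petasis methylenation (Cp2TiMe2, toluene, 70 °C) should give the exocyclic enol ether (4R,5S)-4-(tert-butyldimethylsilyloxy)-5-[(tert-butyldimethylsilyloxy)methyl]-2-methylideneoxolane F1. Mild acid-catalysed hydration (pyridinium p-toluenesulfonate, wet THF, 0 °C) then adds water across the enol ether and returns the ring–chain pair at 5.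

Step 4. What may go wrong: hydride delivery with poor facial selectivity, loss of a proton from the oxocarbenium ion followed by expulsion of the C3 silyloxy group (drift toward a furan), or acid cleavage of the primary silyl ether. Fallback: the route sets out from 5 and the O1–C5 bond is made by substitution instead of by reduction of a cation. Reagent-controlled reduction of the ketone ((R)-2-methyl-CBS-oxazaborolidine, BH3·SMe2, THF, −20 °C) should give (2S,4R,5S)-4,6-bis(tert-butyldimethylsilyloxy)hexane-2,5-diol F2. The less hindered methyl carbinol is then mesylated selectively (MsCl, 2,4,6-collidine, CH2Cl2, −20 °C) to (2S,4R,5S)-4,6-bis(tert-butyldimethylsilyloxy)-5-hydroxyhexan-2-yl methanesulfonate F3. KOtBu in THF closes the ring by intramolecular Williamson etherification (5-exo-tet) with inversion at the methyl-bearing carbon, which comes back to the route at 8. The weak points of this fallback are the selectivity of the reduction of a methyl alkyl ketone and the discrimination between the two secondary hydroxyls.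

Step 13. What may go wrong: over-oxidation to the carboxylic acid, stalling at partial conversion, or loss of the peri silyl ether in hot dioxane. Fallback: the route sets out from 14 and the aldehyde carbon is carried in at the right oxidation level. The benzylic lithium species 15 is acylated with ethyl diethoxyacetate to methyl 3-chloro-2-(3,3-diethoxy-2-oxopropyl)-4,6-bis(methoxymethoxy)benzoate F4. Aqueous trifluoroacetic acid (TFA/H2O, 40 °C) removes the MOM groups, hydrolyses the acetal and closes the lactone to 5-chloro-6,8-dihydroxy-1-oxo-1H-isochromene-3-carbaldehyde F5. Silylation of both phenols (TIPSOTf, 2,6-lutidine, CH2Cl2) returns to the route at 21.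

Further compounds
F1 | step 3 | (4R,5S)-4-(tert-butyldimethylsilyloxy)-5-[(tert-butyldimethylsilyloxy)methyl]-2-methylideneoxolane | C=C1C[C@@H](O[Si](C)(C)C(C)(C)C)[C@H](CO[Si](C)(C)C(C)(C)C)O1
F2 | step 4 | (2S,4R,5S)-4,6-bis(tert-butyldimethylsilyloxy)hexane-2,5-diol | C[C@H](O)C[C@@H](O[Si](C)(C)C(C)(C)C)[C@H](CO[Si](C)(C)C(C)(C)C)O
F3 | step 4 | (2S,4R,5S)-4,6-bis(tert-butyldimethylsilyloxy)-5-hydroxyhexan-2-yl methanesulfonate | C[C@H](OS(C)(=O)=O)C[C@@H](O[Si](C)(C)C(C)(C)C)[C@H](CO[Si](C)(C)C(C)(C)C)O
F4 | step 13 | methyl 3-chloro-2-(3,3-diethoxy-2-oxopropyl)-4,6-bis(methoxymethoxy)benzoate | COC(=O)c1c(CC(=O)C(OCC)OCC)c(Cl)c(OCOC)cc1OCOC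
F5 | step 13 | 5-chloro-6,8-dihydroxy-1-oxo-1H-isochromene-3-carbaldehyde | O=Cc1cc2c(Cl)c(O)cc(O)c2c(=O)o1
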